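**Plan**
1. Retrosynthetic cuts, in order: the four aryl O–CH3 bonds (the phenols are carried as methyl ethers), the chalcone Cα=Cβ bond (aldol), the C8–acetyl bond (Friedel–Crafts), the lactone O1–C2 bond, ring A at C4a–C8a (Claisen cyclisation, key cut), and the open chain at C5–C6 (acylation of an acetoacetate dianion).
2. Enabling feature: C4 with its phenyl group, the C3–C2 arm and the C4a–C5 arm form a 3-phenylglutarate unit that is still prochiral before ring A exists, and C6, C7, C8 and C8a are one acetoacetate unit, so ring A (the phloroglucinol ring) can be closed from an open 3,5-dioxo ester.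
3. Forward order: glutarate desymmetrised, chain joined at C5–C6, ring A closed at C4a–C8a, lactone ring closed at O1–C2, then C8 acetylation, aldol condensation and demethylation.
4. Stereochemistry: the only stereocentre, C4 (R), comes from the catalytic enantioselective methanolysis of 3-phenylglutaric anhydride. It is never alpha to a carbonyl group and is carried through unchanged; the E alkene comes from the aldol condensation.

Key step: step 5

Atom labels (O1, C2 … C8a) are those of the chroman-2-one core of the target.
Assumption: the quinidine-derived catalyst of step 1 is taken to open the anhydride to the (S)-hemiester 2; if the sense proves to be the opposite, the quinine-derived pseudoenantiomer is used and nothing else changes.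

**Step 1**
Reactants: 1 3-phenylglutaric anhydride (4-phenyloxane-2,6-dione)
Product: 2 (3S)-5-methoxy-5-oxo-3-phenylpentanoic acid
Conditions: MeOH (10 equiv), 3,5-bis(trifluoromethyl)benzenesulfonamide of 9-amino-9-deoxy-epi-quinidine (10 mol%), MTBE, rt
Reagents that add atoms: methanol, CO
Why: Enantioselective alcoholysis (desymmetrisation) of a prochiral cyclic anhydride under bifunctional catalysis, in which the quinuclidine nitrogen activates methanol and the sulfonamide N–H one of the two enantiotopic carbonyl groups, sets the stereocentre (the later C4), and crystallisation of an amine salt of 2 can raise the enantiopurity.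

**Step 2**
Reactants: 2 (3S)-5-methoxy-5-oxo-3-phenylpentanoic acid
Product: 3 1-tert-butyl 5-methyl (3R)-3-phenylpentanedioate
Conditions: Cl3CC(=NH)OtBu (2 equiv), BF3·OEt2 (cat), CH2Cl2–cyclohexane, rt
Reagents that add atoms: tert-butyl 2,2,2-trichloroacetimidate, CC(C)(C)OC(=N)C(Cl)(Cl)Cl
Why: Acid-catalysed tert-butylation of a carboxylic acid by a trichloroacetimidate leaves the methyl ester and the stereocentre alone (the descriptor changes from S to R only because the ranking of the two arms changes).

**Step 3**
Reactants: 3 1-tert-butyl 5-methyl (3R)-3-phenylpentanedioate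
Product: 4 (3R)-5-tert-butoxy-5-oxo-3-phenylpentanoic acid
Conditions: LiOH·H2O (1.2 equiv), THF–H2O, 0 °C → rt; 1 M HCl to pH 3
Reagents that add atoms: lithium hydroxide, [Li+].[OH-]
Why: Saponification by hydroxide attack at the acyl carbon is fast for the methyl ester and blocked by steric hindrance at the tert-butyl ester, so the two arms exchange their roles without touching the stereocentre.

**Step 4**
Reactants: 4 (3R)-5-tert-butoxy-5-oxo-3-phenylpentanoic acid; 5 methyl acetoacetate (methyl 3-oxobutanoate)
Product: 7 9-tert-butyl 1-methyl (7R)-3,5-dioxo-7-phenylnonanedioate, via acyl imidazolide 6 (not isolated)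
Conditions: 4, 1,1'-carbonyldiimidazole (1.1 equiv), THF, rt; added at −78 °C to the dianion of 5 (3 equiv; NaH, then n-BuLi, THF, 0 °C), −78 → 0 °C; 1 M HCl
Reagents that add atoms: none
Why: Claisen-type C-acylation of the acetoacetate dianion at its terminal (gamma) carbon by an acyl imidazolide builds the 3,5-dioxo ester, and the mild imidazolide, used at once, should not let the ester arm close onto the activated arm to the symmetrical anhydride, so the stereocentre keeps its configuration.

**Step 5**
Reactants: 7 9-tert-butyl 1-methyl (7R)-3,5-dioxo-7-phenylnonanedioate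
Product: 9 tert-butyl (3R)-3-phenyl-3-(2,4,6-trihydroxyphenyl)propanoate, via trione tautomer 8 (not isolated)
Conditions: LiN(iPr)2 (3.5 equiv), THF, −78 °C → rt, argon; aq NH4Cl, then 1 M HCl to pH 4 at 0 °C
Reagents that add atoms: none
Why: Proposed new method: LiN(iPr)2 first removes the doubly activated protons at C6 and C8 and then a proton of the C4a methylene beside the C5 ketone, and this terminal carbanion, the most reactive site of the polyanion, adds to the methyl ester carbonyl C8a; loss of methoxide gives trione 8, which is deprotonated at C4a at once and leaves the equilibrium as the aromatic phloroglucinolate. The closest known reactions are the sodium methoxide Claisen cyclisation of methyl 3,5-dioxohexanoate to phloroglucinol, the same closure of C2- and C4-blocked 3,5-dioxo esters to cyclohexane-1,3,5-triones and the Dieckmann-type closure of 5-oxoalkanoates to 2-alkylcyclohexane-1,3-diones, and what is new is an unactivated methylene as the nucleophile beside two enolised dicarbonyl units. Ring A closes in the 6-(enolendo)-exo-trig mode. No stereocentre is formed, and C4, which is beta to every carbonyl group and has no acidic proton, is not touched. The step needs C-acylation at C4a in preference to attack of the C6 carbanion on the other ester (which would give a 2-acylcyclohexane-1,3-dione) and to O-acylation towards the 4-hydroxy-2-pyranone; the bulk of the tert-butyl ester shuts off the first, the kinetic lithium polyanion in THF should react at carbon, and aromatisation makes the wanted closure irreversible.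

**Step 6**
Reactants: 9 tert-butyl (3R)-3-phenyl-3-(2,4,6-trihydroxyphenyl)propanoate
Product: 11 (4R)-5,7-dihydroxy-4-phenyl-3,4-dihydro-2H-chromen-2-one, via hydroxy acid 10 (not isolated)
Conditions: CF3CO2H–H2O (95:5), 0 °C → rt; evaporate; PhMe, 60 °C
Reagents that add atoms: none
Why: Acidolysis of the tert-butyl ester by alkyl–oxygen cleavage (water takes up the tert-butyl cation before it can alkylate the electron-rich ring) is followed by acid-catalysed lactonisation of the 3-(2-hydroxyaryl)propanoic acid, and since the two hydroxyl groups ortho to the side chain are equivalent only one lactone can form.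

**Step 7**
Reactants: 11 (4R)-5,7-dihydroxy-4-phenyl-3,4-dihydro-2H-chromen-2-one
Product: 12 (4R)-5,7-dimethoxy-4-phenyl-3,4-dihydro-2H-chromen-2-one
Conditions: MeI (3 equiv), K2CO3 (3 equiv), dry acetone, reflux
Reagents that add atoms: iodomethane, CI
Why: Williamson O-methylation of the two phenols under anhydrous carbonate leaves the aryl lactone closed, and the C5 methyl ether from now on makes O1 the only oxygen that can hold the lactone.

**Step 8**
Reactants: 12 (4R)-5,7-dimethoxy-4-phenyl-3,4-dihydro-2H-chromen-2-one
Product: 13 (4R)-8-acetyl-5,7-dimethoxy-4-phenyl-3,4-dihydro-2H-chromen-2-one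
Conditions: AcOH (1.5 equiv), (CF3CO)2O (3 equiv), 85% H3PO4 (cat), CH2Cl2, 0 °C → rt
Reagents that add atoms: acetic acid, CC(=O)O
Why: Friedel–Crafts acylation by the mixed anhydride acetyl trifluoroacetate should go to C8, which is para to the C5 methoxy group, ortho to the C7 methoxy group and has only the ring oxygen as its second neighbour, in preference to C6, which lies between two methoxy groups, and a minor 6-acetyl isomer would be removed by chromatography.

**Step 9**
Reactants: 13 (4R)-8-acetyl-5,7-dimethoxy-4-phenyl-3,4-dihydro-2H-chromen-2-one; 14 3,4-dimethoxybenzaldehyde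
Product: 17 (4R)-8-[(2E)-3-(3,4-dimethoxyphenyl)prop-2-enoyl]-5,7-dimethoxy-4-phenyl-3,4-dihydro-2H-chromen-2-one, via ring-opened keto acid 15 (not isolated), via ring-opened chalcone acid 16 (not isolated)
Conditions: KOH (50% aq), EtOH, rt; 1 M HCl, 0 °C, extraction; then EDC·HCl (1.3 equiv), DMAP (cat), CH2Cl2, rt
Reagents that add atoms: none
Why: Hydroxide first opens the aryl lactone, so that the ketone reacts as an ordinary 2-hydroxy-4,6-dimethoxyacetophenone in a Claisen–Schmidt (crossed aldol) condensation whose E1cB dehydration gives the E enone, and carbodiimide lactonisation then closes the ring again on the only free phenol, the one at C8a.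

**Step 10**
Reactants: 17 (4R)-8-[(2E)-3-(3,4-dimethoxyphenyl)prop-2-enoyl]-5,7-dimethoxy-4-phenyl-3,4-dihydro-2H-chromen-2-one
Product: 18 (4R)-8-[(2E)-3-(3,4-dihydroxyphenyl)prop-2-enoyl]-5,7-dihydroxy-4-phenyl-3,4-dihydro-2H-chromen-2-one
Conditions: BBr3 (8 equiv), CH2Cl2, −78 → 0 °C; ice-water
Reagents that add atoms: none
Why: Lewis-acid cleavage of the four aryl methyl ethers (O–B complexation, then SN2 attack of bromide at methyl, the C7 ether helped by chelation to the ketone) is a standard way to polyhydroxychalcones, and the aryl lactone and the enone should survive at or below 0 °C.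

**Compound list**
1 | 3-phenylglutaric anhydride (4-phenyloxane-2,6-dione) | O=C1CC(c2ccccc2)CC(=O)O1 | starting material
2 | (3S)-5-methoxy-5-oxo-3-phenylpentanoic acid | OC(=O)C[C@H](c1ccccc1)CC(=O)OC | intermediate
3 | 1-tert-butyl 5-methyl (3R)-3-phenylpentanedioate | CC(C)(C)OC(=O)C[C@H](c1ccccc1)CC(=O)OC | intermediate
4 | (3R)-5-tert-butoxy-5-oxo-3-phenylpentanoic acid | CC(C)(C)OC(=O)C[C@H](c1ccccc1)CC(=O)O | intermediate
5 | methyl acetoacetate (methyl 3-oxobutanoate) | CC(=O)CC(=O)OC | starting material
6 | tert-butyl (3R)-5-(1H-imidazol-1-yl)-5-oxo-3-phenylpentanoate (acyl imidazolide, not isolated) | CC(C)(C)OC(=O)C[C@H](c1ccccc1)CC(=O)n1ccnc1 | intermediate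
7 | 9-tert-butyl 1-methyl (7R)-3,5-dioxo-7-phenylnonanedioate | CC(C)(C)OC(=O)C[C@H](c1ccccc1)CC(=O)CC(=O)CC(=O)OC | intermediate
8 | tert-butyl (3S)-3-phenyl-3-(2,4,6-trioxocyclohexyl)propanoate (trione tautomer, not isolated; same spatial arrangement as 9, the descriptor differs by ranking only) | CC(C)(C)OC(=O)C[C@H](c1ccccc1)C1C(=O)CC(=O)CC1=O | intermediate
9 | tert-butyl (3R)-3-phenyl-3-(2,4,6-trihydroxyphenyl)propanoate | CC(C)(C)OC(=O)C[C@H](c1ccccc1)c1c(O)cc(O)cc1O | intermediate
10 | (3R)-3-phenyl-3-(2,4,6-trihydroxyphenyl)propanoic acid (hydroxy acid, not isolated) | OC(=O)C[C@H](c1ccccc1)c1c(O)cc(O)cc1O | intermediate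
11 | (4R)-5,7-dihydroxy-4-phenyl-3,4-dihydro-2H-chromen-2-one | O=C1C[C@H](c2ccccc2)c2c(O)cc(O)cc2O1 | intermediate
12 | (4R)-5,7-dimethoxy-4-phenyl-3,4-dihydro-2H-chromen-2-one | O=C1C[C@H](c2ccccc2)c2c(OC)cc(OC)cc2O1 | intermediate
13 | (4R)-8-acetyl-5,7-dimethoxy-4-phenyl-3,4-dihydro-2H-chromen-2-one | O=C1C[C@H](c2ccccc2)c2c(OC)cc(OC)c(C(C)=O)c2O1 | intermediate
14 | 3,4-dimethoxybenzaldehyde | COc1ccc(C=O)cc1OC | starting material
15 | (3R)-3-(3-acetyl-2-hydroxy-4,6-dimethoxyphenyl)-3-phenylpropanoic acid (ring-opened keto acid, not isolated) | OC(=O)C[C@H](c1ccccc1)c1c(OC)cc(OC)c(C(C)=O)c1O | intermediate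
16 | (3R)-3-{3-[(2E)-3-(3,4-dimethoxyphenyl)prop-2-enoyl]-2-hydroxy-4,6-dimethoxyphenyl}-3-phenylpropanoic acid (ring-opened chalcone acid, not isolated) | OC(=O)C[C@H](c1ccccc1)c1c(OC)cc(OC)c(C(=O)/C=C/c2ccc(OC)c(OC)c2)c1O | intermediate
17 | (4R)-8-[(2E)-3-(3,4-dimethoxyphenyl)prop-2-enoyl]-5,7-dimethoxy-4-phenyl-3,4-dihydro-2H-chromen-2-one | O=C1C[C@H](c2ccccc2)c2c(OC)cc(OC)c(C(=O)/C=C/c3ccc(OC)c(OC)c3)c2O1 | intermediate
18 | (4R)-8-[(2E)-3-(3,4-dihydroxyphenyl)prop-2-enoyl]-5,7-dihydroxy-4-phenyl-3,4-dihydro-2H-chromen-2-one | O=C1C[C@H](c2ccccc2)c2c(O)cc(O)c(C(=O)/C=C/c3ccc(O)c(O)c3)c2O1 | target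

**Totals**
Total step count: 10. Longest linear sequence: 10 steps (1 → 18); 5 and 14 are commercial.

**Steps most likely to fail**

1. Step 5 (proposed new method). The third deprotonation may not take place at C4a, or the ring closure of the aggregated polyanion may be too slow, so that O-acylation towards the pyranone or intermolecular condensation takes over. The fallback gives up the de novo ring and makes the C4–phenyl bond on a preformed aromatic ring by known chemistry. It does not set out from a numbered compound of the route but replaces compounds 1 to 11 by commercial 5,7-dimethoxy-2H-chromen-2-one F1 and phenylboronic acid F2. Rhodium-catalysed asymmetric 1,4-addition of the boronic acid to the coumarin (Rh(acac)(C2H4)2, (R)-SEGPHOS, dioxane–H2O, 60 °C), a reaction already shown on coumarins, should give the (4R)-4-phenyl lactone directly. The ligand enantiomer is the one that gives the (R)-lactone from the parent coumarin. The product is compound 12, where the route is rejoined.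

2. Step 8. Acylation may not distinguish well enough between C8 and C6, so that the 6-acetyl isomer forms in quantity. The fallback sets out from compound 12 and acylates at a stage where the two free ring positions are equivalent. MeI and K2CO3 in acetone–MeOH at reflux open the lactone and methylate the liberated phenol to give methyl (3R)-3-phenyl-3-(2,4,6-trimethoxyphenyl)propanoate F3. Acetylation as in step 8 can then give only one ketone, methyl (3R)-3-(3-acetyl-2,4,6-trimethoxyphenyl)-3-phenylpropanoate F4. BCl3 (3 equiv, CH2Cl2, −78 °C → rt) cleaves only the two methoxy groups ortho to the ketone, by chelation, to give methyl (3R)-3-(3-acetyl-2,4-dihydroxy-6-methoxyphenyl)-3-phenylpropanoate F5. The phenol next to the side chain closes the lactone with loss of methanol (TsOH cat, PhMe, 80 °C), giving (4R)-8-acetyl-7-hydroxy-5-methoxy-4-phenyl-3,4-dihydro-2H-chromen-2-one F6; the surviving C5 methyl ether allows no other lactone. MeI and K2CO3 in acetone then give compound 13, where the route is rejoined.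

3. Step 10. The non-chelated C5 ether may be cleaved only slowly, and during the long exposure to BBr3 and HBr the lactone may open and reclose on the other oxygen, or the 2-hydroxychalcone may cyclise to a flavanone. The fallback sets out from compound 11 and uses benzyl ethers, which come off at −78 °C. BnBr and K2CO3 in DMF give (4R)-5,7-bis(benzyloxy)-4-phenyl-3,4-dihydro-2H-chromen-2-one F7. Acetylation as in step 8 gives (4R)-8-acetyl-5,7-bis(benzyloxy)-4-phenyl-3,4-dihydro-2H-chromen-2-one F8. The aldol and relactonisation sequence of step 9 with 3,4-bis(benzyloxy)benzaldehyde F9 passes through (3R)-3-[3-acetyl-4,6-bis(benzyloxy)-2-hydroxyphenyl]-3-phenylpropanoic acid F10 and (3R)-3-{4,6-bis(benzyloxy)-3-[(2E)-3-[3,4-bis(benzyloxy)phenyl]prop-2-enoyl]-2-hydroxyphenyl}-3-phenylpropanoic acid F11. It gives (4R)-5,7-bis(benzyloxy)-8-{(2E)-3-[3,4-bis(benzyloxy)phenyl]prop-2-enoyl}-4-phenyl-3,4-dihydro-2H-chromen-2-one F12. BCl3 with pentamethylbenzene in CH2Cl2 at −78 °C then removes the four benzyl groups without touching the enone or the lactone and gives compound 18.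

**Further compounds**
F1 | step 5 | 5,7-dimethoxy-2H-chromen-2-one | COc1cc(OC)c2ccc(=O)oc2c1
F2 | step 5 | phenylboronic acid | OB(O)c1ccccc1
F3 | step 8 | methyl (3R)-3-phenyl-3-(2,4,6-trimethoxyphenyl)propanoate | COC(=O)C[C@H](c1ccccc1)c1c(OC)cc(OC)cc1OC
F4 | step 8 | methyl (3R)-3-(3-acetyl-2,4,6-trimethoxyphenyl)-3-phenylpropanoate | COC(=O)C[C@H](c1ccccc1)c1c(OC)cc(OC)c(C(C)=O)c1OC
F5 | step 8 | methyl (3R)-3-(3-acetyl-2,4-dihydroxy-6-methoxyphenyl)-3-phenylpropanoate | COC(=O)C[C@H](c1ccccc1)c1c(OC)cc(O)c(C(C)=O)c1O
F6 | step 8 | (4R)-8-acetyl-7-hydroxy-5-methoxy-4-phenyl-3,4-dihydro-2H-chromen-2-one | O=C1C[C@H](c2ccccc2)c2c(OC)cc(O)c(C(C)=O)c2O1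
F7 | step 10 | (4R)-5,7-bis(benzyloxy)-4-phenyl-3,4-dihydro-2H-chromen-2-one | O=C1C[C@H](c2ccccc2)c2c(OCc3ccccc3)cc(OCc3ccccc3)cc2O1
F8 | step 10 | (4R)-8-acetyl-5,7-bis(benzyloxy)-4-phenyl-3,4-dihydro-2H-chromen-2-one | O=C1C[C@H](c2ccccc2)c2c(OCc3ccccc3)cc(OCc3ccccc3)c(C(C)=O)c2O1
F9 | step 10 | 3,4-bis(benzyloxy)benzaldehyde | O=Cc1ccc(OCc2ccccc2)c(OCc2ccccc2)c1
F10 | step 10 | (3R)-3-[3-acetyl-4,6-bis(benzyloxy)-2-hydroxyphenyl]-3-phenylpropanoic acid | OC(=O)C[C@H](c1ccccc1)c1c(OCc2ccccc2)cc(OCc2ccccc2)c(C(C)=O)c1O
F11 | step 10 | (3R)-3-{4,6-bis(benzyloxy)-3-[(2E)-3-[3,4-bis(benzyloxy)phenyl]prop-2-enoyl]-2-hydroxyphenyl}-3-phenylpropanoic acid | OC(=O)C[C@H](c1ccccc1)c1c(OCc2ccccc2)cc(OCc2ccccc2)c(C(=O)/C=C/c2ccc(OCc3ccccc3)c(OCc3ccccc3)c2)c1O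
F12 | step 10 | (4R)-5,7-bis(benzyloxy)-8-{(2E)-3-[3,4-bis(benzyloxy)phenyl]prop-2-enoyl}-4-phenyl-3,4-dihydro-2H-chromen-2-one | O=C1C[C@H](c2ccccc2)c2c(OCc3ccccc3)cc(OCc3ccccc3)c(C(=O)/C=C/c3ccc(OCc4ccccc4)c(OCc4ccccc4)c3)c2O1
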